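**Numbering used below:** C1–C6 are the ester carbon, the propanoate CH, and the dioxane carbons C3–C6; C1′ is the ring carbinol carbon. The target is the (2R,3S,6R,1′R) isomer encoded by the SMILES.

## Retrosynthetic overview

1. The 1,2-dioxane is closed last: 6-endo iodo-peroxycyclisation of a (3S)-β-hydroperoxy ester onto the (E)-trisubstituted C5=C6 alkene sets C6, then deiodination and desilylation.
2. The C3–OOH group comes from SN2 perhydrolysis (inversion) of a trans-β-lactone made from the anti-β-hydroxy acid.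
3. The C4–C5 bond, which joins the two stereochemical domains, is made by a visible-light nickel/photoredox coupling of an (E)-alkenyl bromide with a malate-derived acetoxy bromide (C2 and C3 from dimethyl (S)-malate).
4. The C1′ carbinol comes from a rhodium-carbenoid O–H insertion/Claisen rearrangement of 6-diazo-2,2-dimethylcyclohexanone with an (R)-allylic alcohol made from (R)-epichlorohydrin (1,3-chirality transfer), followed by Wacker oxidation and double methylenation.
5. Ring order: the carbocycle is bought as 2,2-dimethylcyclohexanone; the dioxane ring is formed at the end.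

## Route

**Step 1**
Reactants: 1 2,2-dimethylcyclohexan-1-one
Product: 3 6-diazo-2,2-dimethylcyclohexan-1-one, via hydroxymethylene ketone 2 (not isolated)
Conditions: NaH, HCO2Et, Et2O, 0 → 23 °C; then MsN3, MeCN, 0 → 23 °C
Reagents that add atoms: ethyl formate, CCOC=O; methanesulfonyl azide, CS(=O)(=O)N=[N+]=[N-]
Why: Claisen formylation can only occur at C6 because C2 is quaternary, and the sodium enolate of 2 undergoes deformylative diazo transfer (Regitz) to the α-diazo ketone.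

**Step 2**
Reactants: 4 (2R)-2-(chloromethyl)oxirane; 5 (4-bromobut-1-yn-1-yl)trimethylsilane
Product: 7 (2R)-1-chloro-7-(trimethylsilyl)hept-6-yn-2-ol, via Grignard reagent 6 (not isolated)
Conditions: Mg, THF, 23 °C; then 4, CuI (10 mol %), THF, −40 → 0 °C
Reagents that add atoms: magnesium, [Mg]
Why: copper-catalysed Grignard opening of the epoxide at its CH2 terminus (SN2 epoxide opening) leaves the bought stereocentre untouched.

**Step 3**
Reactants: 7 (2R)-1-chloro-7-(trimethylsilyl)hept-6-yn-2-ol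
Product: 10 (3R)-oct-1-en-7-yn-3-ol, via epoxide 8 (not isolated), via silyl enynol 9 (not isolated)
Conditions: Me3SI (4 equiv), n-BuLi (4.5 equiv), THF, −10 → 23 °C; then MeOH, K2CO3, 23 °C
Reagents that add atoms: trimethylsulfonium iodide, C[S+](C)C.[I-]
Why: base closes the chlorohydrin to epoxide 8, dimethylsulfonium methylide opens it at CH2 and the betaine loses Me2S to give the one-carbon-homologated allylic alcohol (epoxide-to-allylic-alcohol homologation) without touching the carbinol centre, and methanolysis then cleaves the C–Si bond.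

**Step 4**
Reactants: 10 (3R)-oct-1-en-7-yn-3-ol
Product: 12 (3R,7E)-8-bromo-7-methylocta-1,7-dien-3-ol, via alkenylalane 11 (not isolated)
Conditions: AlMe3 (3 equiv), Cp2ZrCl2 (25 mol %), CH2Cl2, 0 → 23 °C; then NBS, THF, −30 °C
Reagents that add atoms: trimethylaluminium, C[Al](C)C; N-bromosuccinimide, O=C1CCC(=O)N1Br
Why: zirconium-catalysed syn methylalumination of the terminal alkyne (Negishi carboalumination) and bromodealumination with retention give the (E)-2-methylalkenyl bromide, the monosubstituted alkene being inert.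

**Step 5**
Reactants: 3 6-diazo-2,2-dimethylcyclohexan-1-one; 12 (3R,7E)-8-bromo-7-methylocta-1,7-dien-3-ol
Product: 14 (2R)-2-[(2E,7E)-8-bromo-7-methylocta-2,7-dien-1-yl]-2-hydroxy-3,3-dimethylcyclohexan-1-one, via enol ether 13 (not isolated)
Conditions: Rh2(OAc)4 (1 mol %), PhH, 80 °C, slow addition of 3 (2 equiv)
Reagents that add atoms: none
Why: rhodium-carbenoid O–H insertion gives the ring-locked (Z)-α-allyloxy enol 13, whose chair Claisen rearrangement with the side chain equatorial transfers the (R) carbinol configuration of 12 to the new (R) tertiary carbinol C1′ (tandem O–H insertion/[3,3]-sigmatropic rearrangement with 1,3-chirality transfer).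

**Step 6**
Reactants: 14 (2R)-2-[(2E,7E)-8-bromo-7-methylocta-2,7-dien-1-yl]-2-hydroxy-3,3-dimethylcyclohexan-1-one
Product: 15 (2R)-2-[(7E)-8-bromo-7-methyl-3-oxooct-7-en-1-yl]-2-hydroxy-3,3-dimethylcyclohexan-1-one
Conditions: Pd(OAc)2 (5 mol %), p-benzoquinone, aq. HBF4, DMA/MeCN/H2O, 23 °C
Reagents that add atoms: water, O
Why: Wacker oxidation of the 1,2-disubstituted alkene places the carbonyl at the carbon distal to the homoallylic hydroxyl, while the trisubstituted bromoalkene does not react.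

**Step 7**
Reactants: 15 (2R)-2-[(7E)-8-bromo-7-methyl-3-oxooct-7-en-1-yl]-2-hydroxy-3,3-dimethylcyclohexan-1-one
Product: 16 (1R)-1-[(7E)-8-bromo-7-methyl-3-methylideneoct-7-en-1-yl]-2,2-dimethyl-6-methylidenecyclohexan-1-ol
Conditions: Ph3PCH3Br, KN(SiMe3)2, THF, 0 → 45 °C
Reagents that add atoms: methyltriphenylphosphonium bromide, C[P+](c1ccccc1)(c1ccccc1)c1ccccc1.[Br-]
Why: twofold Wittig methylenation converts both ketones into the two 1,1-disubstituted alkenes of the target without affecting the quaternary carbinol.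

**Step 8**
Reactants: 16 (1R)-1-[(7E)-8-bromo-7-methyl-3-methylideneoct-7-en-1-yl]-2,2-dimethyl-6-methylidenecyclohexan-1-ol
Product: 17 {[(1R)-1-[(7E)-8-bromo-7-methyl-3-methylideneoct-7-en-1-yl]-2,2-dimethyl-6-methylidenecyclohexyl]oxy}triethylsilane
Conditions: TESOTf, 2,6-lutidine, CH2Cl2, −78 → 0 °C
Reagents that add atoms: triethylsilyl trifluoromethanesulfonate, CC[Si](CC)(CC)OS(=O)(=O)C(F)(F)F
Why: silyl ether protection masks the tertiary alcohol so that it cannot add to the neighbouring 1,1-disubstituted alkene in the later iodonium step.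

**Step 9**
Reactants: 18 dimethyl (2S)-2-hydroxybutanedioate
Product: 19 dimethyl (2S,3R)-2-hydroxy-3-methylbutanedioate
Conditions: LiN(iPr)2 (2.2 equiv), THF, −78 °C; MeI, −78 → −20 °C
Reagents that add atoms: iodomethane, CI
Why: the chelated alkoxide–enolate dianion is methylated anti to the carbinol substituent (Fráter–Seebach alkylation), so the future C2 methyl centre is set by the bought malate centre.

**Step 10**
Reactants: 19 dimethyl (2S,3R)-2-hydroxy-3-methylbutanedioate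
Product: 20 methyl (2R,3S)-3,4-dihydroxy-2-methylbutanoate
Conditions: BH3·SMe2, NaBH4 (5 mol %), THF, 0 → 23 °C; MeOH
Reagents that add atoms: none
Why: the alkoxyborane formed at the hydroxyl delivers hydride only to the adjacent ester (hydroxyl-directed chemoselective borane reduction), leaving the propanoate ester.

**Step 11**
Reactants: 20 methyl (2R,3S)-3,4-dihydroxy-2-methylbutanoate
Product: 22 methyl (2R,3S)-3-(acetyloxy)-4-bromo-2-methylbutanoate, via cyclic orthoester 21 (not isolated)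
Conditions: MeC(OMe)3, PPTS (cat.), CH2Cl2, 23 °C; then AcBr, 0 → 23 °C
Reagents that add atoms: trimethyl orthoacetate, CC(OC)(OC)OC; acetyl bromide, CC(=O)Br
Why: the dioxolanylium ion from 21 is opened by bromide at the primary carbon (one-pot acetoxy bromide formation from a 1,2-diol), so the secondary C–O bond and its configuration are retained.

**Step 12** (photochemical key step)
Reactants: 17 {[(1R)-1-[(7E)-8-bromo-7-methyl-3-methylideneoct-7-en-1-yl]-2,2-dimethyl-6-methylidenecyclohexyl]oxy}triethylsilane; 22 methyl (2R,3S)-3-(acetyloxy)-4-bromo-2-methylbutanoate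
Product: 23 methyl (2R,3R,5E)-3-(acetyloxy)-12-{(1R)-2,2-dimethyl-6-methylidene-1-[(triethylsilyl)oxy]cyclohexyl}-2,6-dimethyl-10-methylidenedodec-5-enoate
Conditions: [Ir(dF(CF3)ppy)2(dtbbpy)]PF6 (1 mol %), NiCl2(dme) (5 mol %), dtbbpy, (Me3Si)3SiH, Na2CO3, DME, blue LEDs (450 nm), 25 °C
Reagents that add atoms: none
Why: under visible light the silyl radical abstracts bromine from 22 and the primary alkyl radical is captured by the alkenylnickel bromide formed from 17, so reductive elimination forms the C4–C5 bond with retention of the (E) geometry (nickel/photoredox cross-electrophile coupling).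

**Step 13**
Reactants: 23 methyl (2R,3R,5E)-3-(acetyloxy)-12-{(1R)-2,2-dimethyl-6-methylidene-1-[(triethylsilyl)oxy]cyclohexyl}-2,6-dimethyl-10-methylidenedodec-5-enoate
Product: 24 (2R,3R,5E)-12-{(1R)-2,2-dimethyl-6-methylidene-1-[(triethylsilyl)oxy]cyclohexyl}-3-hydroxy-2,6-dimethyl-10-methylidenedodec-5-enoic acid
Conditions: LiOH, THF/MeOH/H2O, 0 → 23 °C; then 1 M HCl to pH 4
Reagents that add atoms: lithium hydroxide, [Li+].[OH-]
Why: ester hydrolysis removes the acetate and the methyl ester to give the anti β-hydroxy acid without touching the stereocentres.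

**Step 14**
Reactants: 24 (2R,3R,5E)-12-{(1R)-2,2-dimethyl-6-methylidene-1-[(triethylsilyl)oxy]cyclohexyl}-3-hydroxy-2,6-dimethyl-10-methylidenedodec-5-enoic acid
Product: 25 (3R,4R)-4-[(2E)-9-{(1R)-2,2-dimethyl-6-methylidene-1-[(triethylsilyl)oxy]cyclohexyl}-3-methyl-7-methylidenenon-2-en-1-yl]-3-methyloxetan-2-one
Conditions: PhSO2Cl, pyridine, 0 °C
Reagents that add atoms: none
Why: carboxyl activation as the mixed sulfonic anhydride and attack by the hydroxyl oxygen close the trans β-lactone with retention at C3 (β-lactonisation by carboxyl activation).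

**Step 15** (new transformation)
Reactants: 25 (3R,4R)-4-[(2E)-9-{(1R)-2,2-dimethyl-6-methylidene-1-[(triethylsilyl)oxy]cyclohexyl}-3-methyl-7-methylidenenon-2-en-1-yl]-3-methyloxetan-2-one
Product: 26 (2R,3S,5E)-12-{(1R)-2,2-dimethyl-6-methylidene-1-[(triethylsilyl)oxy]cyclohexyl}-3-hydroperoxy-2,6-dimethyl-10-methylidenedodec-5-enoic acid
Conditions: anhydrous H2O2 in Et2O (10 equiv), Yb(OTf)3 (10 mol %), 0 → 23 °C
Reagents that add atoms: hydrogen peroxide, OO
Why: Proposed new method: Lewis-acid activation of the lactone carbonyl turns the carboxylate into a leaving group and the α-effect nucleophile H2O2 attacks the secondary β-carbon from the back side (alkyl–oxygen cleavage), giving the β-hydroperoxy acid with inversion to the (3S) configuration of the target; the closest known reaction types are the SN2 alkyl–oxygen opening of β-lactones by neutral or soft nucleophiles and the Lewis-acid-promoted opening of oxetanes by hydrogen peroxide with inversion.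

**Step 16**
Reactants: 26 (2R,3S,5E)-12-{(1R)-2,2-dimethyl-6-methylidene-1-[(triethylsilyl)oxy]cyclohexyl}-3-hydroperoxy-2,6-dimethyl-10-methylidenedodec-5-enoic acid
Product: 27 methyl (2R,3S,5E)-12-{(1R)-2,2-dimethyl-6-methylidene-1-[(triethylsilyl)oxy]cyclohexyl}-3-hydroperoxy-2,6-dimethyl-10-methylidenedodec-5-enoate
Conditions: TMSCHN2, PhMe/MeOH, 0 °C
Reagents that add atoms: (trimethylsilyl)diazomethane, C[Si](C)(C)C=[N+]=[N-]
Why: diazoalkane esterification methylates only the carboxylic acid because the hydroperoxide is too weak an acid to protonate the reagent, and the ester prevents iodolactonisation in the next step.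

**Step 17**
Reactants: 27 methyl (2R,3S,5E)-12-{(1R)-2,2-dimethyl-6-methylidene-1-[(triethylsilyl)oxy]cyclohexyl}-3-hydroperoxy-2,6-dimethyl-10-methylidenedodec-5-enoate
Product: 28 methyl (2R)-2-[(3S,5S,6R)-6-(6-{(1R)-2,2-dimethyl-6-methylidene-1-[(triethylsilyl)oxy]cyclohexyl}-4-methylidenehexyl)-5-iodo-6-methyl-1,2-dioxan-3-yl]propanoate
Conditions: NIS, CH2Cl2, −78 → −20 °C, dark
Reagents that add atoms: N-iodosuccinimide, O=C1CCC(=O)N1I
Why: the hydroperoxide adds anti to the iodonium ion at the more substituted alkene carbon through a chair transition state with the C3 substituent equatorial (6-endo iodo-peroxycyclisation), so the (E) alkene geometry puts the long chain equatorial and the methyl axial and sets the quaternary C6 as (R).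

**Step 18**
Reactants: 28 methyl (2R)-2-[(3S,5S,6R)-6-(6-{(1R)-2,2-dimethyl-6-methylidene-1-[(triethylsilyl)oxy]cyclohexyl}-4-methylidenehexyl)-5-iodo-6-methyl-1,2-dioxan-3-yl]propanoate
Product: 29 methyl (2R)-2-[(3S,6R)-6-(6-{(1R)-2,2-dimethyl-6-methylidene-1-[(triethylsilyl)oxy]cyclohexyl}-4-methylidenehexyl)-6-methyl-1,2-dioxan-3-yl]propanoate
Conditions: Bu3SnH (large excess), Et3B, air, PhMe, −40 → 0 °C
Reagents that add atoms: none
Why: tin hydride reduction at high stannane concentration and low temperature traps the C5 radical before it can attack the neighbouring O–O bond.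

**Step 19**
Reactants: 29 methyl (2R)-2-[(3S,6R)-6-(6-{(1R)-2,2-dimethyl-6-methylidene-1-[(triethylsilyl)oxy]cyclohexyl}-4-methylidenehexyl)-6-methyl-1,2-dioxan-3-yl]propanoate
Product: 30 methyl (2R)-2-[(3S,6R)-6-{6-[(1R)-1-hydroxy-2,2-dimethyl-6-methylidenecyclohexyl]-4-methylidenehexyl}-6-methyl-1,2-dioxan-3-yl]propanoate
Conditions: HF·pyridine, THF/pyridine, 0 → 23 °C
Reagents that add atoms: none
Why: buffered fluoride desilylation cleaves the tertiary silyl ether and leaves the peroxide, the ester and the allylic alcohol intact.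

## Compound list

1 | 2,2-dimethylcyclohexan-1-one | CC1(C)CCCCC1=O | starting material
2 | 6-(hydroxymethylidene)-2,2-dimethylcyclohexan-1-one | CC1(C)CCCC(=CO)C1=O | intermediate
3 | 6-diazo-2,2-dimethylcyclohexan-1-one | CC1(C)CCCC(=[N+]=[N-])C1=O | intermediate
4 | (2R)-2-(chloromethyl)oxirane | ClC[C@H]1CO1 | starting material
5 | (4-bromobut-1-yn-1-yl)trimethylsilane | C[Si](C)(C)C#CCCBr | starting material
6 | [4-(trimethylsilyl)but-3-yn-1-yl]magnesium bromide | C[Si](C)(C)C#CCC[Mg]Br | intermediate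
7 | (2R)-1-chloro-7-(trimethylsilyl)hept-6-yn-2-ol | ClC[C@H](O)CCCC#C[Si](C)(C)C | intermediate
8 | (2R)-2-[5-(trimethylsilyl)pent-4-yn-1-yl]oxirane | C1[C@H](O1)CCCC#C[Si](C)(C)C | intermediate
9 | (3R)-8-(trimethylsilyl)oct-1-en-7-yn-3-ol | C=C[C@H](O)CCCC#C[Si](C)(C)C | intermediate
10 | (3R)-oct-1-en-7-yn-3-ol | C=C[C@H](O)CCCC#C | intermediate
11 | [(1E,6R)-6-[(dimethylalumanyl)oxy]-2-methylocta-1,7-dien-1-yl]dimethylalumane | C=C[C@H](O[Al](C)C)CCC/C(C)=C/[Al](C)C | intermediate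
12 | (3R,7E)-8-bromo-7-methylocta-1,7-dien-3-ol | C=C[C@H](O)CCC/C(C)=C/Br | intermediate
13 | 2-{[(3R,7E)-8-bromo-7-methylocta-1,7-dien-3-yl]oxy}-6,6-dimethylcyclohex-1-en-1-ol | OC1=C(O[C@@H](C=C)CCC/C(C)=C/Br)CCCC1(C)C | intermediate
14 | (2R)-2-[(2E,7E)-8-bromo-7-methylocta-2,7-dien-1-yl]-2-hydroxy-3,3-dimethylcyclohexan-1-one | Br/C=C(C)/CCC/C=C/C[C@]1(O)C(=O)CCCC1(C)C | intermediate
15 | (2R)-2-[(7E)-8-bromo-7-methyl-3-oxooct-7-en-1-yl]-2-hydroxy-3,3-dimethylcyclohexan-1-one | Br/C=C(C)/CCCC(=O)CC[C@]1(O)C(=O)CCCC1(C)C | intermediate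
16 | (1R)-1-[(7E)-8-bromo-7-methyl-3-methylideneoct-7-en-1-yl]-2,2-dimethyl-6-methylidenecyclohexan-1-ol | Br/C=C(C)/CCCC(=C)CC[C@]1(O)C(=C)CCCC1(C)C | intermediate
17 | {[(1R)-1-[(7E)-8-bromo-7-methyl-3-methylideneoct-7-en-1-yl]-2,2-dimethyl-6-methylidenecyclohexyl]oxy}triethylsilane | Br/C=C(C)/CCCC(=C)CC[C@]1(O[Si](CC)(CC)CC)C(=C)CCCC1(C)C | intermediate
18 | dimethyl (2S)-2-hydroxybutanedioate | COC(=O)[C@@H](O)CC(=O)OC | starting material
19 | dimethyl (2S,3R)-2-hydroxy-3-methylbutanedioate | COC(=O)[C@@H](O)[C@@H](C)C(=O)OC | intermediate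
20 | methyl (2R,3S)-3,4-dihydroxy-2-methylbutanoate | OC[C@@H](O)[C@@H](C)C(=O)OC | intermediate
21 | methyl (2R)-2-[(4S)-2-methoxy-2-methyl-1,3-dioxolan-4-yl]propanoate | COC1(C)OC[C@@H](O1)[C@@H](C)C(=O)OC | intermediate
22 | methyl (2R,3S)-3-(acetyloxy)-4-bromo-2-methylbutanoate | BrC[C@@H](OC(C)=O)[C@@H](C)C(=O)OC | intermediate
23 | methyl (2R,3R,5E)-3-(acetyloxy)-12-{(1R)-2,2-dimethyl-6-methylidene-1-[(triethylsilyl)oxy]cyclohexyl}-2,6-dimethyl-10-methylidenedodec-5-enoate | COC(=O)[C@H](C)[C@H](OC(C)=O)C/C=C(\C)CCCC(=C)CC[C@]1(O[Si](CC)(CC)CC)C(=C)CCCC1(C)C | intermediate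
24 | (2R,3R,5E)-12-{(1R)-2,2-dimethyl-6-methylidene-1-[(triethylsilyl)oxy]cyclohexyl}-3-hydroxy-2,6-dimethyl-10-methylidenedodec-5-enoic acid | OC(=O)[C@H](C)[C@H](O)C/C=C(\C)CCCC(=C)CC[C@]1(O[Si](CC)(CC)CC)C(=C)CCCC1(C)C | intermediate
25 | (3R,4R)-4-[(2E)-9-{(1R)-2,2-dimethyl-6-methylidene-1-[(triethylsilyl)oxy]cyclohexyl}-3-methyl-7-methylidenenon-2-en-1-yl]-3-methyloxetan-2-one | O=C1O[C@H](C/C=C(\C)CCCC(=C)CC[C@]2(O[Si](CC)(CC)CC)C(=C)CCCC2(C)C)[C@H]1C | intermediate
26 | (2R,3S,5E)-12-{(1R)-2,2-dimethyl-6-methylidene-1-[(triethylsilyl)oxy]cyclohexyl}-3-hydroperoxy-2,6-dimethyl-10-methylidenedodec-5-enoic acid | OC(=O)[C@H](C)[C@@H](OO)C/C=C(\C)CCCC(=C)CC[C@]1(O[Si](CC)(CC)CC)C(=C)CCCC1(C)C | intermediate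
27 | methyl (2R,3S,5E)-12-{(1R)-2,2-dimethyl-6-methylidene-1-[(triethylsilyl)oxy]cyclohexyl}-3-hydroperoxy-2,6-dimethyl-10-methylidenedodec-5-enoate | COC(=O)[C@H](C)[C@@H](OO)C/C=C(\C)CCCC(=C)CC[C@]1(O[Si](CC)(CC)CC)C(=C)CCCC1(C)C | intermediate
28 | methyl (2R)-2-[(3S,5S,6R)-6-(6-{(1R)-2,2-dimethyl-6-methylidene-1-[(triethylsilyl)oxy]cyclohexyl}-4-methylidenehexyl)-5-iodo-6-methyl-1,2-dioxan-3-yl]propanoate | COC(=O)[C@H](C)[C@@H]1C[C@H](I)[C@@](C)(CCCC(=C)CC[C@]2(O[Si](CC)(CC)CC)C(=C)CCCC2(C)C)OO1 | intermediate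
29 | methyl (2R)-2-[(3S,6R)-6-(6-{(1R)-2,2-dimethyl-6-methylidene-1-[(triethylsilyl)oxy]cyclohexyl}-4-methylidenehexyl)-6-methyl-1,2-dioxan-3-yl]propanoate | COC(=O)[C@H](C)[C@@H]1CC[C@@](C)(CCCC(=C)CC[C@]2(O[Si](CC)(CC)CC)C(=C)CCCC2(C)C)OO1 | intermediate
30 | methyl (2R)-2-[(3S,6R)-6-{6-[(1R)-1-hydroxy-2,2-dimethyl-6-methylidenecyclohexyl]-4-methylidenehexyl}-6-methyl-1,2-dioxan-3-yl]propanoate | C=C(CCC[C@]1(C)CC[C@@H]([C@@H](C)C(=O)OC)OO1)CC[C@]1(O)C(=C)CCCC1(C)C | target

## Step count and risks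

Total steps: 19. Longest linear sequence: 15 (steps 2–8, then 12–19). All four stereocentres trace back to (R)-epichlorohydrin (C1′) and dimethyl (S)-malate (C2, C3, and through C3 the quaternary C6).

**Step 15 (the proposed new perhydrolysis).** Hydrogen peroxide may attack the acyl carbon instead, or the homoallylic alkene may take part in an ionising pathway. The fallback uses only known chemistry; it sets out from 23 and comes back at 29. Ester 23 is reduced with LiAlH4 to (2S,3R,5E)-12-{(1R)-2,2-dimethyl-6-methylidene-1-[(triethylsilyl)oxy]cyclohexyl}-2,6-dimethyl-10-methylidenedodec-5-ene-1,3-diol F3. In one flask (n-BuLi, TsCl; then n-BuLi) the diol is taken through the primary sulfonate (2S,3R,5E)-12-{(1R)-2,2-dimethyl-6-methylidene-1-[(triethylsilyl)oxy]cyclohexyl}-3-hydroxy-2,6-dimethyl-10-methylidenedodec-5-en-1-yl 4-methylbenzenesulfonate F4 to the oxetane (2R,3S)-2-[(2E)-9-{(1R)-2,2-dimethyl-6-methylidene-1-[(triethylsilyl)oxy]cyclohexyl}-3-methyl-7-methylidenenon-2-en-1-yl]-3-methyloxetane F5. Ethereal H2O2 with catalytic TMSOTf opens the oxetane at the substituted carbon with inversion (the known Lewis-acid perhydrolysis of oxetanes) to give (2S,3S,5E)-12-{(1R)-2,2-dimethyl-6-methylidene-1-[(triethylsilyl)oxy]cyclohexyl}-3-hydroperoxy-2,6-dimethyl-10-methylidenedodec-5-en-1-ol F6. NIS cyclisation then gives (2S)-2-[(3S,5S,6R)-6-(6-{(1R)-2,2-dimethyl-6-methylidene-1-[(triethylsilyl)oxy]cyclohexyl}-4-methylidenehexyl)-5-iodo-6-methyl-1,2-dioxan-3-yl]propan-1-ol F7, and Bu3SnH gives (2S)-2-[(3S,6R)-6-(6-{(1R)-2,2-dimethyl-6-methylidene-1-[(triethylsilyl)oxy]cyclohexyl}-4-methylidenehexyl)-6-methyl-1,2-dioxan-3-yl]propan-1-ol F8. Oxidation with TEMPO and PhI(OAc)2 in MeCN/H2O passes through (2R)-2-[(3S,6R)-6-(6-{(1R)-2,2-dimethyl-6-methylidene-1-[(triethylsilyl)oxy]cyclohexyl}-4-methylidenehexyl)-6-methyl-1,2-dioxan-3-yl]propanal F9 to (2R)-2-[(3S,6R)-6-(6-{(1R)-2,2-dimethyl-6-methylidene-1-[(triethylsilyl)oxy]cyclohexyl}-4-methylidenehexyl)-6-methyl-1,2-dioxan-3-yl]propanoic acid F10, which TMSCHN2 converts into 29.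

**Step 5 (carbenoid O–H insertion/Claisen).** The carbenoid from 3 has β-hydrogens and can collapse to the enone by 1,2-hydride shift, and the enol may tautomerise before it rearranges. The fallback sets out from 1 and 12 and comes back at 14. Ketone 1 is brominated (Br2, AcOH) to 6-bromo-2,2-dimethylcyclohexan-1-one F1. Etherification with alcohol 12 (Ag2O, CH2Cl2) gives 2-{[(3R,7E)-8-bromo-7-methylocta-1,7-dien-3-yl]oxy}-6,6-dimethylcyclohexan-1-one F2. Its potassium enolate (KH, 18-crown-6, THF, −20 → 23 °C) undergoes the known anionic oxy-Claisen rearrangement of α-allyloxy ketone enolates through the same chair and delivers 14.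

**Step 18 (deiodination next to the peroxide).** The C5 radical can displace at oxygen and give an epoxide with loss of the O–O bond. The fallback avoids the iodide; it sets out from 27 and comes back at 29. Intramolecular peroxymercuration of 27 with Hg(OAc)2 in CH2Cl2 at 0 °C gives methyl (2R)-2-[(3S,5S,6R)-5-(acetoxymercurio)-6-(6-{(1R)-2,2-dimethyl-6-methylidene-1-[(triethylsilyl)oxy]cyclohexyl}-4-methylidenehexyl)-6-methyl-1,2-dioxan-3-yl]propanoate F11. Alkaline NaBH4 (aq. NaOH, CH2Cl2, −10 °C) then effects hydrido-demercuration, in which hydrogen transfer from the mercury hydride is fast, and gives 29.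

## Further compounds

F1 | step 5 | 6-bromo-2,2-dimethylcyclohexan-1-one | CC1(C)CCCC(Br)C1=O
F2 | step 5 | 2-{[(3R,7E)-8-bromo-7-methylocta-1,7-dien-3-yl]oxy}-6,6-dimethylcyclohexan-1-one | O=C1C(O[C@@H](C=C)CCC/C(C)=C/Br)CCCC1(C)C
F3 | step 15 | (2S,3R,5E)-12-{(1R)-2,2-dimethyl-6-methylidene-1-[(triethylsilyl)oxy]cyclohexyl}-2,6-dimethyl-10-methylidenedodec-5-ene-1,3-diol | OC[C@H](C)[C@H](O)C/C=C(\C)CCCC(=C)CC[C@]1(O[Si](CC)(CC)CC)C(=C)CCCC1(C)C
F4 | step 15 | (2S,3R,5E)-12-{(1R)-2,2-dimethyl-6-methylidene-1-[(triethylsilyl)oxy]cyclohexyl}-3-hydroxy-2,6-dimethyl-10-methylidenedodec-5-en-1-yl 4-methylbenzenesulfonate | Cc1ccc(cc1)S(=O)(=O)OC[C@H](C)[C@H](O)C/C=C(\C)CCCC(=C)CC[C@]1(O[Si](CC)(CC)CC)C(=C)CCCC1(C)C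
F5 | step 15 | (2R,3S)-2-[(2E)-9-{(1R)-2,2-dimethyl-6-methylidene-1-[(triethylsilyl)oxy]cyclohexyl}-3-methyl-7-methylidenenon-2-en-1-yl]-3-methyloxetane | C1O[C@H](C/C=C(\C)CCCC(=C)CC[C@]2(O[Si](CC)(CC)CC)C(=C)CCCC2(C)C)[C@H]1C
F6 | step 15 | (2S,3S,5E)-12-{(1R)-2,2-dimethyl-6-methylidene-1-[(triethylsilyl)oxy]cyclohexyl}-3-hydroperoxy-2,6-dimethyl-10-methylidenedodec-5-en-1-ol | OC[C@H](C)[C@@H](OO)C/C=C(\C)CCCC(=C)CC[C@]1(O[Si](CC)(CC)CC)C(=C)CCCC1(C)C
F7 | step 15 | (2S)-2-[(3S,5S,6R)-6-(6-{(1R)-2,2-dimethyl-6-methylidene-1-[(triethylsilyl)oxy]cyclohexyl}-4-methylidenehexyl)-5-iodo-6-methyl-1,2-dioxan-3-yl]propan-1-ol | OC[C@H](C)[C@@H]1C[C@H](I)[C@@](C)(CCCC(=C)CC[C@]2(O[Si](CC)(CC)CC)C(=C)CCCC2(C)C)OO1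
F8 | step 15 | (2S)-2-[(3S,6R)-6-(6-{(1R)-2,2-dimethyl-6-methylidene-1-[(triethylsilyl)oxy]cyclohexyl}-4-methylidenehexyl)-6-methyl-1,2-dioxan-3-yl]propan-1-ol | OC[C@H](C)[C@@H]1CC[C@@](C)(CCCC(=C)CC[C@]2(O[Si](CC)(CC)CC)C(=C)CCCC2(C)C)OO1
F9 | step 15 | (2R)-2-[(3S,6R)-6-(6-{(1R)-2,2-dimethyl-6-methylidene-1-[(triethylsilyl)oxy]cyclohexyl}-4-methylidenehexyl)-6-methyl-1,2-dioxan-3-yl]propanal | O=C[C@H](C)[C@@H]1CC[C@@](C)(CCCC(=C)CC[C@]2(O[Si](CC)(CC)CC)C(=C)CCCC2(C)C)OO1
F10 | step 15 | (2R)-2-[(3S,6R)-6-(6-{(1R)-2,2-dimethyl-6-methylidene-1-[(triethylsilyl)oxy]cyclohexyl}-4-methylidenehexyl)-6-methyl-1,2-dioxan-3-yl]propanoic acid | OC(=O)[C@H](C)[C@@H]1CC[C@@](C)(CCCC(=C)CC[C@]2(O[Si](CC)(CC)CC)C(=C)CCCC2(C)C)OO1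
F11 | step 18 | methyl (2R)-2-[(3S,5S,6R)-5-(acetoxymercurio)-6-(6-{(1R)-2,2-dimethyl-6-methylidene-1-[(triethylsilyl)oxy]cyclohexyl}-4-methylidenehexyl)-6-methyl-1,2-dioxan-3-yl]propanoate | COC(=O)[C@H](C)[C@@H]1C[C@H]([Hg]OC(C)=O)[C@@](C)(CCCC(=C)CC[C@]2(O[Si](CC)(CC)CC)C(=C)CCCC2(C)C)OO1
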